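(The readings stem from a simulated flask with made-up constants, and the scatter is random.)

Over 20.0 h of Tuesday's run, the flask asked about has shown how its capture divides between target and other capture product.

all flasks: substrate 0.20 M

|  | second nucleophile | solid first nucleophile | remark | time |
|---|---|---|---|---|
| Tuesday's | 1.2 equiv | 3 equiv | the very flask that is asked about, followed so far |  |
| flask | 1.20 equiv | 3.00 equiv |  | 40 h |

- Tuesday's (time / h: target / %, other capture product / %): 3.00: 0.2, 25.2; 6.00: 0, 30.5; 10.0: 3.1, 32.7; 12.0: 3.1, 33.2; 15.0: 2.5, 33.2; 20.0: 1.1, 35.1

(each reading ± 1 percentage point)

- the numbers in the tables scatter by 1 percentage point (one standard deviation)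
- at the start none of the solid first nucleophile is in solution

- share of target in target plus other capture product at 30 min
- share of target in target plus other capture product at 40 h
- which of target and other capture product there is more of at 40 h

1. Zero of the scale: if each charged equivalent captured alike, target per other capture product would equal the charge ratio, 2.50, a share of 71.4%.

2. First way: the readings at 10.0 h and 12.0 h average 3.10% target and 33.0% other capture product, a share of 8.59%.

3. Second way: the separate readings at 15.0 h and 20.0 h average 1.80% and 34.1%, a share of 5.01%.

4. The two ways part. The second leans on the low 1.1% at 20.0 h, yet the pair means of target differ by 1.3 percentage points, against a scatter of 1 point for such a difference. The parting is therefore read as scatter, and the pairs are pooled.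

5. Pooled, target per other capture product is 0.0730. Divided by the charge ratio, this gives the capture factor, a selectivity factor per charged equivalent, of 0.0292; the statistical case is 1. This reckoning carries the pooled share, 6.81%, to 40 h. For 30 min it takes the share at 3.00 h and 6.00 h, 0.358%.

6. The forecast gives 1% at 30 min, higher than this reckoning's 0.358%, and 7% at 40 h, with other capture product ahead: “Its delayed appearance fits the first nucleophile having to dissolve first”.

7. The flask gives 0.803% at 30 min and 6.40% at 40 h, with 34.4% other capture product against 2.35% target. Its capture factor is 0.0273, far below the statistical 1. The flask holds 0% substrate at 40.0 h, and its share later on stands at 6.40%.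

    first nucleophile + intermediate → target (k = 5.50 /M/h)
    solid first nucleophile ⇌ first nucleophile, rate k2*(cs2 - [first nucleophile]) while solid is left; crystals form when [first nucleophile] > cs2 (solubility = 0.170 M, k = 0.0380 /h)
    substrate → intermediate (k = 0.410 /h)
    intermediate → solvolysis product (k = 2.10 /h)
    first nucleophile ⇌ dormant form (K = 3.20, k = 0.0280 /h)
    second nucleophile + intermediate → other capture product (k = 5.60 /M/h)

8. A neighbouring flask takes 3.00 equiv of second nucleophile, its other charges and its time held as in the flask, so its charge ratio is 1.00. The capture factor from Tuesday's run then gives that flask a share of 2.84%. That neighbouring flask gives 2.51%, ending with 1.50% target against 58.1% other capture product.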